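Everything hinges on opening ring A at the C4–C5 bond (halimane numbering). The feature exploited is that the C19 ester on C4 and the C1=C10 double bond make up a γ,δ-unsaturated ester (C19–C4–C5–C10=C1) whose termini C4 and C1 are additionally linked by C2–C3, so an Ireland–Claisen rearrangement of a lactone-derived silyl ketene acetal delivers ring A directly. In one operation a δ-lactone is traded for the carbocycle while the quaternary C4, the C5 methine and the ring A alkene are created and the configuration of a sacrificial C1 carbinol is relayed to both centres. The precursor is a (6R)-3-methyl-δ-valerolactone carrying the complete ring B cyclohexenyl unit (C8 and C9 set, allyl on C9) at C6.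

Key step: step 9

Remark: halimane numbering is used for positions throughout; the methyl-bearing carbon of the glutarate-derived fragment is racemic and is carried as an epimer pair (compounds 8, 9, 13, 14, 15) until step 9 makes it planar.

Step 1
Reactants: 1 2-methylcyclohex-2-en-1-one
Product: 3 trimethyl{[(3R)-2,3-dimethylcyclohex-1-en-1-yl]oxy}silane, via dimethylaluminium enolate 2 (not isolated)
Conditions: AlMe3, CuTC (copper thiophene-2-carboxylate, C5H3CuO2S, cat.), chiral phosphoramidite L* [O,O'-(1,1'-binaphthalene-2,2'-diyl) N,N-bis(1-phenylethyl)phosphoramidite, enantiomer giving the 3R product] (cat.), Et2O, −30 °C; then Me3SiOTf, THF, −30 °C to rt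
Reagents that add atoms: trimethylaluminium C[Al](C)C; trimethylsilyl trifluoromethanesulfonate C[Si](C)(C)OS(=O)(=O)C(F)(F)F
Why: Copper-catalysed asymmetric conjugate addition: the monovalent copper–phosphoramidite complex delivers methyl to one face of the enone (ligand enantiomer chosen for the R centre, the future C8), and O-silylation of the regiodefined aluminium enolate stores the enolate position for step 2.

Step 2
Reactants: 3 trimethyl{[(3R)-2,3-dimethylcyclohex-1-en-1-yl]oxy}silane; 4 allyl bromide
Product: 6 (2S,3R)-2-allyl-2,3-dimethylcyclohexan-1-one, via lithium enolate 5 (not isolated)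
Conditions: MeLi, THF, 0 °C to rt; then 4, DMPU, −78 to 0 °C
Reagents that add atoms: none
Why: Enolate alkylation: MeLi cleaves the Si–O bond to the tetrasubstituted lithium enolate, and allyl bromide should attack anti to the neighbouring methyl (held pseudoaxial by allylic strain), so the C9 quaternary centre forms with the two methyls cis.

Step 3
Reactants: 7 2-methylglutaric anhydride (racemic)
Product: 8 5-[methoxy(methyl)amino]-2-methyl-5-oxopentanoic acid (racemic)
Conditions: MeNHOMe·HCl, pyridine, CH2Cl2, 0 °C to rt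
Reagents that add atoms: N,O-dimethylhydroxylamine hydrochloride CNOC.Cl
Why: Aminolysis of a cyclic anhydride: the amine should attack the less hindered carbonyl remote from the methyl branch, which puts the Weinreb amide on the future C1 and the acid on the future C19; no stereocentre is set and any regioisomer should be separable after step 4.

Step 4
Reactants: 8 5-[methoxy(methyl)amino]-2-methyl-5-oxopentanoic acid
Product: 9 methyl 5-[methoxy(methyl)amino]-2-methyl-5-oxopentanoate (racemic)
Conditions: Me3SiCHN2, PhMe/MeOH, 0 °C to rt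
Reagents that add atoms: trimethylsilyldiazomethane C[Si](C)(C)C=[N+]=[N-]
Why: Diazoalkane esterification (O-methylation of the carboxylate by the protonated reagent) is neutral and leaves the Weinreb amide alone; the racemic centre is of no consequence because step 9 makes it planar.

Step 5
Reactants: 6 (2S,3R)-2-allyl-2,3-dimethylcyclohexan-1-one
Product: 10 (E)-2,4,6-triisopropylbenzenesulfonyl hydrazone of 6
Conditions: 2,4,6-triisopropylbenzenesulfonyl hydrazide, HCl (cat.), MeCN, rt
Reagents that add atoms: 2,4,6-triisopropylbenzenesulfonyl hydrazide CC(C)c1cc(C(C)C)c(S(=O)(=O)NN)c(C(C)C)c1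
Why: Sulfonylhydrazone condensation, acid-catalysed because the carbonyl is flanked by a quaternary carbon; the N–N bond should settle anti to that carbon (E), syn to the only α-CH2, as the Shapiro deprotonation requires.

Step 6
Reactants: 10 (E)-2,4,6-triisopropylbenzenesulfonyl hydrazone of 6; 9 methyl 5-[methoxy(methyl)amino]-2-methyl-5-oxopentanoate
Product: 13 methyl 5-[(5R,6S)-6-allyl-5,6-dimethylcyclohex-1-en-1-yl]-2-methyl-5-oxopentanoate, via alkenyllithium 11 (not isolated), via alkenylmagnesium bromide 12 (not isolated)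
Conditions: n-BuLi (2.1 equiv), THF, −78 to 0 °C; MgBr2·OEt2, −78 °C; then 9, −78 to 0 °C
Reagents that add atoms: none
Why: Shapiro reaction followed by Weinreb ketone synthesis: double deprotonation and loss of sulfinate and N2 can only give the alkene toward the CH2 side (the other α-carbon is quaternary), and after transmetalation to the less basic magnesium species the chelate-stabilised addition to the Weinreb amide should outpace attack at the α-branched methyl ester.

Step 7
Reactants: 13 methyl 5-[(5R,6S)-6-allyl-5,6-dimethylcyclohex-1-en-1-yl]-2-methyl-5-oxopentanoate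
Product: 14 methyl (5R)-5-[(5R,6S)-6-allyl-5,6-dimethylcyclohex-1-en-1-yl]-5-hydroxy-2-methylpentanoate
Conditions: (S)-2-methyl-CBS-oxazaborolidine, catecholborane, PhMe, −78 °C
Reagents that add atoms: none
Why: Corey–Bakshi–Shibata reduction: with the cyclohexenyl group as the large and the CH2 chain as the small substituent, the (S)-catalyst should deliver hydride 1,2 to give the (R)-C1 carbinol (same spatial sense as (R)-1-phenylethanol from acetophenone), leaving both alkenes and the ester untouched; the configuration is to be confirmed by Mosher ester analysis before step 9.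

Step 8
Reactants: 14 methyl (5R)-5-[(5R,6S)-6-allyl-5,6-dimethylcyclohex-1-en-1-yl]-5-hydroxy-2-methylpentanoate
Product: 15 (6R)-6-[(5R,6S)-6-allyl-5,6-dimethylcyclohex-1-en-1-yl]-3-methyloxan-2-one
Conditions: PPTS (cat.), PhMe, 4 Å MS, 60 °C
Reagents that add atoms: none
Why: Acid-catalysed lactonisation (intramolecular transesterification) closes the six-membered lactone on the C1 oxygen with loss of methanol; the weak pyridinium acid is chosen so that the allylic C1–O bond does not ionise and C1 keeps its configuration.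

Step 9
Reactants: 15 (6R)-6-[(5R,6S)-6-allyl-5,6-dimethylcyclohex-1-en-1-yl]-3-methyloxan-2-one
Product: 18 (1S,5S,6R,8aR)-5-allyl-1,5,6-trimethyl-1,2,3,5,6,7,8,8a-octahydronaphthalene-1-carboxylic acid (halimane positions 4S,5R,8R,9S), via silyl ketene acetal 16 (not isolated), via trimethylsilyl ester 17 (not isolated)
Conditions: LDA (LiN(iPr)2), Me3SiCl/Et3N (premixed), THF, −78 °C to rt; PhMe, 110 °C; then 1 M HCl, THF, rt
Reagents that add atoms: none
Why: LDA deprotonates C4 and the in situ Me3SiCl quench gives silyl ketene acetal 16, whose geometry is fixed by the lactone ring (C3 cis to the ring oxygen); on heating a concerted suprafacial [3,3] shift (Ireland–Claisen rearrangement) makes the C4–C5 bond while the C1–O bond breaks and the alkene moves from C5=C10 to C1=C10, and acidic work-up frees the acid from silyl ester 17. The closest known reaction type is the Ireland–Claisen rearrangement of silyl ketene acetals of 6-alkenyl δ-valerolactones (and 6-alkenyl-1,4-dioxan-2-ones), which exchanges the lactone for a cyclohexene (dihydropyran) carboxylic acid. Ring A, the only ring closed, forms by this sigmatropic ring transposition: the C2–C3 bridge between C1 and C4 forbids a chair, so the six-membered carbocycle closes through a boat-shaped, bicyclo[2.2.2]-like transition state. C5 is controlled by the (R)-C1 carbinol, because the departing oxygen and the arriving C4 must use the same alkene face with the C1–H bond turned outward toward C9, and C4 by the ring-locked ketene acetal within that boat, which leaves the carboxyl on the side of C6 (trans to H5) and the methyl outside (cis to H5), i.e. 4S,5R. The selectivity needed is complete transfer of the C1 configuration to C4 and C5; the tether (boat only) and the fixed ketene acetal geometry secure it, and the required ring B face is the one opposite the pseudoaxial C9 methyl, so substrate bias should not oppose it. The bath is kept at or below 110 °C so that the 1,5-diene formed by the C9 allyl group and the ring alkene does not enter a Cope rearrangement.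

Step 10
Reactants: 18 (1S,5S,6R,8aR)-5-allyl-1,5,6-trimethyl-1,2,3,5,6,7,8,8a-octahydronaphthalene-1-carboxylic acid
Product: 19 methyl (1S,5S,6R,8aR)-5-allyl-1,5,6-trimethyl-1,2,3,5,6,7,8,8a-octahydronaphthalene-1-carboxylate
Conditions: Me3SiCHN2, PhMe/MeOH, 0 °C to rt
Reagents that add atoms: trimethylsilyldiazomethane C[Si](C)(C)C=[N+]=[N-]
Why: Diazoalkane esterification methylates the hindered acid on oxygen without touching either alkene or any stereocentre.

Step 11
Reactants: 19 methyl (1S,5S,6R,8aR)-5-allyl-1,5,6-trimethyl-1,2,3,5,6,7,8,8a-octahydronaphthalene-1-carboxylate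
Product: 21 methyl (1S,5S,6R,8aR)-5-(3-hydroxypropyl)-1,5,6-trimethyl-1,2,3,5,6,7,8,8a-octahydronaphthalene-1-carboxylate, via B-alkyl-9-BBN adduct 20 (not isolated)
Conditions: 9-BBN, THF, 0 °C to rt; then 30% H2O2, aq NaOH, 0 °C
Reagents that add atoms: hydrogen peroxide OO
Why: Hydroboration–oxidation: the bulky 9-BBN adds anti-Markovnikov to the monosubstituted alkene only, ignoring the trisubstituted C1=C10 bond, and alkaline peroxide at 0 °C gives the primary alcohol while the ester on quaternary C4 resists hydrolysis.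

Step 12
Reactants: 21 methyl (1S,5S,6R,8aR)-5-(3-hydroxypropyl)-1,5,6-trimethyl-1,2,3,5,6,7,8,8a-octahydronaphthalene-1-carboxylate
Product: 22 methyl (1S,5S,6R,8aR)-1,5,6-trimethyl-5-(3-oxopropyl)-1,2,3,5,6,7,8,8a-octahydronaphthalene-1-carboxylate
Conditions: Dess–Martin periodinane, CH2Cl2, 0 °C to rt
Reagents that add atoms: none
Why: Dess–Martin oxidation stops cleanly at the aldehyde under near-neutral conditions that leave the ester and the ring alkene alone.

Step 13
Reactants: 22 methyl (1S,5S,6R,8aR)-1,5,6-trimethyl-5-(3-oxopropyl)-1,2,3,5,6,7,8,8a-octahydronaphthalene-1-carboxylate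
Product: 23 methyl (1S,5S,6R,8aR)-5-(but-3-yn-1-yl)-1,5,6-trimethyl-1,2,3,5,6,7,8,8a-octahydronaphthalene-1-carboxylate
Conditions: dimethyl (1-diazo-2-oxopropyl)phosphonate, K2CO3, MeOH, 0 °C to rt
Reagents that add atoms: dimethyl (1-diazo-2-oxopropyl)phosphonate COP(=O)(OC)C(=[N+]=[N-])C(C)=O
Why: Ohira–Bestmann (Seyferth–Gilbert) homologation: the diazomethylphosphonate anion formed in situ converts the aldehyde through a vinylidene 1,2-shift into the terminal alkyne, adding C14; the aldehyde has no α-stereocentre to epimerise.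

Step 14
Reactants: 23 methyl (1S,5S,6R,8aR)-5-(but-3-yn-1-yl)-1,5,6-trimethyl-1,2,3,5,6,7,8,8a-octahydronaphthalene-1-carboxylate
Product: 25 methyl (1S,5S,6R,8aR)-5-[(3E)-5-hydroxy-3-methylpent-3-en-1-yl]-1,5,6-trimethyl-1,2,3,5,6,7,8,8a-octahydronaphthalene-1-carboxylate, via alkenylalane 24 (not isolated)
Conditions: AlMe3, Cp2ZrCl2 (cat.), CH2Cl2, 0 °C to rt; then (CH2O)n, THF, 0 °C to rt
Reagents that add atoms: trimethylaluminium C[Al](C)C; formaldehyde (as paraformaldehyde) C=O
Why: Negishi zirconium-catalysed carboalumination: syn addition of Me–Al across the terminal alkyne puts the methyl on C13 and aluminium on C14, and the alkenylalane adds to formaldehyde with retention to give the (13E)-allylic alcohol (chain trans to CH2OH); the ester on quaternary C4 is hindered enough to survive AlMe3 at this temperature.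

Step 15
Reactants: 25 methyl (1S,5S,6R,8aR)-5-[(3E)-5-hydroxy-3-methylpent-3-en-1-yl]-1,5,6-trimethyl-1,2,3,5,6,7,8,8a-octahydronaphthalene-1-carboxylate
Product: 26 methyl (1S,5S,6R,8aR)-5-{2-[(2S,3S)-3-(hydroxymethyl)-2-methyloxiran-2-yl]ethyl}-1,5,6-trimethyl-1,2,3,5,6,7,8,8a-octahydronaphthalene-1-carboxylate
Conditions: Ti(OiPr)4 (cat.), L-(+)-diethyl tartrate, t-BuOOH, 4 Å MS, CH2Cl2, −20 °C
Reagents that add atoms: tert-butyl hydroperoxide CC(C)(C)OO
Why: Sharpless asymmetric epoxidation: L-(+)-diethyl tartrate, which converts geraniol into its (2S,3S)-epoxide, directs oxygen to the corresponding face of this geraniol-type alkene to set 13S and 14S; the C1=C10 alkene lacks a directing hydroxyl and does not react.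

Step 16
Reactants: 26 methyl (1S,5S,6R,8aR)-5-{2-[(2S,3S)-3-(hydroxymethyl)-2-methyloxiran-2-yl]ethyl}-1,5,6-trimethyl-1,2,3,5,6,7,8,8a-octahydronaphthalene-1-carboxylate
Product: 27 methyl (1S,5S,6R,8aR)-1,5,6-trimethyl-5-[(3R,4S)-3,4,5-trihydroxy-3-methylpentyl]-1,2,3,5,6,7,8,8a-octahydronaphthalene-1-carboxylate
Conditions: HClO4 (cat.), THF/H2O, 0 °C
Reagents that add atoms: water O
Why: Acid-catalysed epoxide hydrolysis: water opens the protonated epoxide at the tertiary C13, which carries positive charge better than C14 next to the CH2OH group, with inversion (13S to 13R), while the C14–O bond is kept (14S).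

Step 17
Reactants: 27 methyl (1S,5S,6R,8aR)-1,5,6-trimethyl-5-[(3R,4S)-3,4,5-trihydroxy-3-methylpentyl]-1,2,3,5,6,7,8,8a-octahydronaphthalene-1-carboxylate
Product: 28 methyl (1S,5S,6R,8aR)-5-[(3R,4S)-4,5-diacetoxy-3-hydroxy-3-methylpentyl]-1,5,6-trimethyl-1,2,3,5,6,7,8,8a-octahydronaphthalene-1-carboxylate (CNP0238486.2)
Conditions: Ac2O, pyridine, rt
Reagents that add atoms: acetic anhydride CC(=O)OC(C)=O
Why: O-Acylation with Ac2O/pyridine in the absence of DMAP esterifies the primary C15 and secondary C14 hydroxyls and should leave the hindered tertiary C13 hydroxyl free; no stereocentre changes.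

Compound list
1 | 2-methylcyclohex-2-en-1-one | CC1=CCCCC1=O | starting material
2 | dimethylaluminium (3R)-2,3-dimethylcyclohex-1-en-1-olate | C[C@@H]1CCCC(O[Al](C)C)=C1C | intermediate (not isolated)
3 | trimethyl{[(3R)-2,3-dimethylcyclohex-1-en-1-yl]oxy}silane | C[C@@H]1CCCC(O[Si](C)(C)C)=C1C | intermediate
4 | allyl bromide | C=CCBr | starting material
5 | lithium (3R)-2,3-dimethylcyclohex-1-en-1-olate | C[C@@H]1CCCC(O[Li])=C1C | intermediate (not isolated)
6 | (2S,3R)-2-allyl-2,3-dimethylcyclohexan-1-one | O=C1CCC[C@@H](C)[C@]1(C)CC=C | intermediate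
7 | 2-methylglutaric anhydride (racemic) | CC1CCC(=O)OC1=O | starting material
8 | 5-[methoxy(methyl)amino]-2-methyl-5-oxopentanoic acid (racemic) | OC(=O)C(C)CCC(=O)N(C)OC | intermediate
9 | methyl 5-[methoxy(methyl)amino]-2-methyl-5-oxopentanoate (racemic) | COC(=O)C(C)CCC(=O)N(C)OC | intermediate
10 | (E)-2,4,6-triisopropylbenzenesulfonyl hydrazone of 6 | CC(C)c1cc(C(C)C)c(c(c1)C(C)C)S(=O)(=O)N/N=C1\CCC[C@@H](C)[C@]1(C)CC=C | intermediate
11 | [(5R,6S)-6-allyl-5,6-dimethylcyclohex-1-en-1-yl]lithium | [Li]C1=CCC[C@@H](C)[C@]1(C)CC=C | intermediate (not isolated)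
12 | [(5R,6S)-6-allyl-5,6-dimethylcyclohex-1-en-1-yl]magnesium bromide | Br[Mg]C1=CCC[C@@H](C)[C@]1(C)CC=C | intermediate (not isolated)
13 | methyl 5-[(5R,6S)-6-allyl-5,6-dimethylcyclohex-1-en-1-yl]-2-methyl-5-oxopentanoate (2RS) | COC(=O)C(C)CCC(=O)C1=CCC[C@@H](C)[C@]1(C)CC=C | intermediate
14 | methyl (5R)-5-[(5R,6S)-6-allyl-5,6-dimethylcyclohex-1-en-1-yl]-5-hydroxy-2-methylpentanoate (2RS) | COC(=O)C(C)CC[C@@H](O)C1=CCC[C@@H](C)[C@]1(C)CC=C | intermediate
15 | (6R)-6-[(5R,6S)-6-allyl-5,6-dimethylcyclohex-1-en-1-yl]-3-methyloxan-2-one (3RS) | CC1CC[C@@H](OC1=O)C2=CCC[C@@H](C)[C@]2(C)CC=C | intermediate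
16 | {[(2R)-2-[(5R,6S)-6-allyl-5,6-dimethylcyclohex-1-en-1-yl]-5-methyl-3,4-dihydro-2H-pyran-6-yl]oxy}trimethylsilane | CC1=C(O[Si](C)(C)C)O[C@H](CC1)C2=CCC[C@@H](C)[C@]2(C)CC=C | intermediate (not isolated)
17 | trimethylsilyl ester of 18 | C[Si](C)(C)OC(=O)[C@@]1(C)CCC=C2[C@H]1CC[C@@H](C)[C@]2(C)CC=C | intermediate (not isolated)
18 | (1S,5S,6R,8aR)-5-allyl-1,5,6-trimethyl-1,2,3,5,6,7,8,8a-octahydronaphthalene-1-carboxylic acid | OC(=O)[C@@]1(C)CCC=C2[C@H]1CC[C@@H](C)[C@]2(C)CC=C | intermediate
19 | methyl ester of 18 | COC(=O)[C@@]1(C)CCC=C2[C@H]1CC[C@@H](C)[C@]2(C)CC=C | intermediate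
20 | B-alkyl-9-borabicyclo[3.3.1]nonane adduct of 19 (boron on the terminal side-chain carbon) | COC(=O)[C@@]1(C)CCC=C2[C@H]1CC[C@@H](C)[C@]2(C)CCCB3C4CCCC3CCC4 | intermediate (not isolated)
21 | 3-hydroxypropyl ester (primary alcohol at C13) | COC(=O)[C@@]1(C)CCC=C2[C@H]1CC[C@@H](C)[C@]2(C)CCCO | intermediate
22 | 3-oxopropyl ester (C13 aldehyde) | COC(=O)[C@@]1(C)CCC=C2[C@H]1CC[C@@H](C)[C@]2(C)CCC=O | intermediate
23 | but-3-ynyl ester (C13≡C14 alkyne) | COC(=O)[C@@]1(C)CCC=C2[C@H]1CC[C@@H](C)[C@]2(C)CCC#C | intermediate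
24 | (E)-alkenyl(dimethyl)alane (Al on C14, methyl on C13) | COC(=O)[C@@]1(C)CCC=C2[C@H]1CC[C@@H](C)[C@]2(C)CC/C(C)=C/[Al](C)C | intermediate (not isolated)
25 | (13E)-allylic alcohol | COC(=O)[C@@]1(C)CCC=C2[C@H]1CC[C@@H](C)[C@]2(C)CC/C(C)=C/CO | intermediate
26 | (13S,14S)-13,14-epoxy-15-ol | COC(=O)[C@@]1(C)CCC=C2[C@H]1CC[C@@H](C)[C@]2(C)CC[C@]3(C)O[C@H]3CO | intermediate
27 | (13R,14S)-13,14,15-triol | COC(=O)[C@@]1(C)CCC=C2[C@H]1CC[C@@H](C)[C@]2(C)CC[C@@](C)(O)[C@H](CO)O | intermediate
28 | CNP0238486.2, (4S,5R,8R,9S,13R,14S)-14,15-diacetate methyl ester | COC(=O)[C@@]1(C)CCC=C2[C@H]1CC[C@@H](C)[C@]2(C)CC[C@@](C)(O)[C@H](COC(C)=O)OC(C)=O | target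

Total step count: 17. Longest linear sequence: 15 steps (steps 1, 2 and 5 to 17, from 2-methylcyclohex-2-en-1-one); steps 3 and 4 make the side fragment.

Steps most likely to fail

Step 9. The rearrangement may stall because the tetrasubstituted ketene acetal has to stack over a trisubstituted alkene flanked by the quaternary C9, so that C-silylation, hydrolysis back to the lactone or thermal degradation overtakes the [3,3] shift. The fallback sets out from hydrazone 10 and returns at ester 19. The alkenylmagnesium species 12 (made as in step 6) would be acylated with methyl 5-[methoxy(methyl)amino]-5-oxopentanoate F1 (from commercial methyl 5-chloro-5-oxopentanoate, MeNHOMe·HCl and pyridine) to the chain-unbranched enone F2. CBS reduction as in step 7 would give the (R)-hydroxy ester F3 and PPTS the 3-unsubstituted (6R)-lactone F4. Its Ireland–Claisen rearrangement runs through the less crowded trisubstituted silyl ketene acetal F5 and silyl ester F6 to the C4–H acid F7, which is esterified to methyl ester F8. The quaternary centre is then made separately by ester enolate alkylation: LDA (THF, −78 °C) gives lithium enolate F9, and MeI should enter from the ring A face that carries H5, away from the C5–C6 bond, to give 19. A C4 epimer, if formed, would be removed at that stage.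

Step 6. The alkenyl anion may form incompletely or be protonated, and the organometallic may attack the methyl ester or enolise the amide. The fallback sets out from ketone 6 and amide 9 and returns at enone 13. KN(SiMe3)2 and PhNTf2 (THF, −78 °C) convert 6, which can enolise only toward its CH2 side, into the enol triflate F10. Cp2Zr(H)Cl reduces the Weinreb amide of 9 selectively to methyl 2-methyl-5-oxopentanoate F11. Nozaki–Hiyama–Kishi coupling (CrCl2, NiCl2 cat., DMF, rt), which tolerates esters and needs no strongly basic carbanion, gives the allylic alcohol F12 as both C1 epimers, and Dess–Martin oxidation of F12 gives 13.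

Step 7. Hydride delivery to a hindered, twisted enone may show poor facial selectivity if the bias from the C9 centre opposes the catalyst. The fallback sets out from enone 13 and returns at acid 18. Luche reduction (NaBH4, CeCl3·7H2O, MeOH, −78 °C) gives 14 together with its (1S)-epimer F13, and PPTS lactonisation gives 15 mixed with the (6S)-lactone F14. The mixture is put through step 9 unchanged. Because the rearrangement is stereospecific, 15 gives 18, while F14 passes through silyl ketene acetal F15 and silyl ester F16 to the C4,C5-bis-epimeric acid F17. F17 is a diastereomer of 18 that differs in how ring A relates to the C8/C9 centres, so it should be separable by chromatography or crystallisation, at the cost of the material that ends up as F17.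

Further compounds
F1 | step 9 | methyl 5-[methoxy(methyl)amino]-5-oxopentanoate | COC(=O)CCCC(=O)N(C)OC
F2 | step 9 | methyl 5-[(5R,6S)-6-allyl-5,6-dimethylcyclohex-1-en-1-yl]-5-oxopentanoate | COC(=O)CCCC(=O)C1=CCC[C@@H](C)[C@]1(C)CC=C
F3 | step 9 | methyl (5R)-5-[(5R,6S)-6-allyl-5,6-dimethylcyclohex-1-en-1-yl]-5-hydroxypentanoate | COC(=O)CCC[C@@H](O)C1=CCC[C@@H](C)[C@]1(C)CC=C
F4 | step 9 | (6R)-6-[(5R,6S)-6-allyl-5,6-dimethylcyclohex-1-en-1-yl]oxan-2-one | O=C1CCC[C@@H](O1)C2=CCC[C@@H](C)[C@]2(C)CC=C
F5 | step 9 | trimethylsilyl ketene acetal of F4 | C[Si](C)(C)OC1=CCC[C@@H](O1)C2=CCC[C@@H](C)[C@]2(C)CC=C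
F6 | step 9 | trimethylsilyl ester of F7 | C[Si](C)(C)OC(=O)[C@H]1CCC=C2[C@H]1CC[C@@H](C)[C@]2(C)CC=C
F7 | step 9 | C4-demethyl analogue of acid 18 (carboxyl cis to C6) | OC(=O)[C@H]1CCC=C2[C@H]1CC[C@@H](C)[C@]2(C)CC=C
F8 | step 9 | methyl ester of F7 | COC(=O)[C@H]1CCC=C2[C@H]1CC[C@@H](C)[C@]2(C)CC=C
F9 | step 9 | lithium enolate of F8 | COC(O[Li])=C1CCC=C2[C@H]1CC[C@@H](C)[C@]2(C)CC=C
F10 | step 6 | (5R,6S)-6-allyl-5,6-dimethylcyclohex-1-en-1-yl trifluoromethanesulfonate | O=S(=O)(OC1=CCC[C@@H](C)[C@]1(C)CC=C)C(F)(F)F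
F11 | step 6 | methyl 2-methyl-5-oxopentanoate (racemic) | COC(=O)C(C)CCC=O
F12 | step 6 | methyl 5-[(5R,6S)-6-allyl-5,6-dimethylcyclohex-1-en-1-yl]-5-hydroxy-2-methylpentanoate, both C5 epimers | COC(=O)C(C)CCC(O)C1=CCC[C@@H](C)[C@]1(C)CC=C
F13 | step 7 | methyl (5S)-5-[(5R,6S)-6-allyl-5,6-dimethylcyclohex-1-en-1-yl]-5-hydroxy-2-methylpentanoate | COC(=O)C(C)CC[C@H](O)C1=CCC[C@@H](C)[C@]1(C)CC=C
F14 | step 7 | (6S)-6-[(5R,6S)-6-allyl-5,6-dimethylcyclohex-1-en-1-yl]-3-methyloxan-2-one | CC1CC[C@H](OC1=O)C2=CCC[C@@H](C)[C@]2(C)CC=C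
F15 | step 7 | trimethylsilyl ketene acetal of F14 | CC1=C(O[Si](C)(C)C)O[C@@H](CC1)C2=CCC[C@@H](C)[C@]2(C)CC=C
F16 | step 7 | trimethylsilyl ester of F17 | C[Si](C)(C)OC(=O)[C@]1(C)CCC=C2[C@@H]1CC[C@@H](C)[C@]2(C)CC=C
F17 | step 7 | (1R,5S,6R,8aS)-5-allyl-1,5,6-trimethyl-1,2,3,5,6,7,8,8a-octahydronaphthalene-1-carboxylic acid (C4,C5-bis-epimer of 18) | OC(=O)[C@]1(C)CCC=C2[C@@H]1CC[C@@H](C)[C@]2(C)CC=C
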